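The target came late. In the violet run it read 0% at 1.50 h, when the substrate already stood at 55.7%. The proposed chain runs from substrate and coupling partner to intermediate A, then with second reagent to intermediate B, then with third reagent to target; homo dimer and side product branch off it.

| setting | violet | green | spring | summer | autumn | midnight |
|---|---|---|---|---|---|---|
| substrate | 0.30 M | 0.30 M | 0.30 M | 0.30 M | 0.30 M | 0.30 M |
| coupling partner | 4 equiv | 4 equiv | 4.00 equiv | 4.00 equiv | 4.00 equiv | 4.00 equiv |
| second reagent | 1.2 equiv | 1.2 equiv | 1.20 equiv | 1.20 equiv | 1.20 equiv | 1.20 equiv |
| third reagent | 0.65 equiv | 2.6 equiv | 1.30 equiv | 1.30 equiv | 1.30 equiv | 1.30 equiv |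
| temperature | 2 °C | 19 °C |  | 10 °C | 25 °C | −5 °C |
| remark | run made earlier | run made earlier | at −5 °C until 1.5 h, from then on at 25 °C |  |  |  |
| time |  |  | 5.0 h | 5.0 h | 5.0 h | 5.0 h |

- violet (time / h: target / %, substrate / %): 0.333: 0.4, 87.3; 0.667: 0, 75.2; 1.50: 0, 55.7; 4.00: 3.5, 23.5
- green (time / h: target / %, substrate / %): 0.333: 2.5, 43.7; 0.833: 11.0, 17.5; 1.50: 27.6, 3.2; 2.50: 48.6, 0.5

(each reading ± 1 percentage point)

- percentages count the substrate that a species holds: one side product counts as two
- the numbers in the tables scatter with a standard deviation of 1 percentage point
- steps that have been proposed: substrate + coupling partner -> intermediate A; second reagent + intermediate A -> intermediate B; third reagent + intermediate B -> target; 2 coupling partner -> homo dimer; substrate + target -> side product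

1. the flask that comes out highest in amount of target, in percent of the substrate charged, or "all alike" when all lie within 1.5 percentage points (spring / summer / autumn / midnight / all alike)
2. target at the end, in percent of the substrate charged, spring
3. target at the end, in percent of the substrate charged, summer
4. target at the end, in percent of the substrate charged, autumn
5. target at the end, in percent of the substrate charged, midnight

With coupling partner charged at 4.00 equiv, I treated the substrate's loss as pseudo-first-order and took its rate constant where the two runs stood at a similar extent: 0.390 h⁻¹ in violet and 2.49 h⁻¹ in green. These readings give an activation energy of 72.8 kJ mol⁻¹, hence 0.170 h⁻¹ at midnight's temperature, 0.959 h⁻¹ at summer's and 4.54 h⁻¹ at autumn's. Midnight's 5.0 h therefore came to an estimated 0.850 on my clock, the number of substrate lifetimes elapsed. I assumed that the later steps kept pace with this clock as the temperature changed.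

The green run gave the ladder. At clock 0.828 its substrate read 43.7% and its target 2.5%. At clock 6.23 its substrate read 0.5%, yet its target read about half of the substrate charged. In the green run the substrate's lifetime, as read, was 0.402 h, shorter than the 2.50 h of that last reading.

On the lowest rung, at early times, 3 steps in series integrate to a target that grows as the cube of the clock and in proportion to each rate. By my clock midnight's end stood on about the same rung as green's first reading, with half the third reagent. I therefore expected 42.7% substrate and 1.35% target, a rough figure given the scatter of 1 percentage point. The other clocks came to 22.7 in autumn, 16.2 in spring and 4.79 in summer, so I ranked autumn first, its clock being longer than the others.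

The forecast also chose autumn, with 62% for spring, 23% for summer, 75% for autumn and 2.5% for midnight, holding that “one slow step from the intermediates fits”. For midnight my figure was lower than its figure.

The flasks gave 72.2% in spring, 27.2% in summer, 82.1% in autumn and 0.928% in midnight, so autumn came out highest.

    substrate + coupling partner → intermediate A (k = 0.0680 M⁻¹ min⁻¹, Ea = 71.0 kJ mol⁻¹)
    second reagent + intermediate A → intermediate B (k = 0.0600 M⁻¹ min⁻¹, Ea = 69.0 kJ mol⁻¹)
    third reagent + intermediate B → target (k = 0.0650 M⁻¹ min⁻¹, Ea = 71.0 kJ mol⁻¹)
    2 coupling partner → homo dimer (k = 0.00190 M⁻¹ min⁻¹, Ea = 67.0 kJ mol⁻¹)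
    substrate + target → side product (k = 0.00410 M⁻¹ min⁻¹, Ea = 79.0 kJ mol⁻¹)
    (constants at 25 °C)

In midnight at 1.83 h, intermediate A was being made 8.10 times faster than it was used up. At the end of midnight intermediate A held 49.8%, against 7.75% in intermediate B, 0.928% in target and 41.5% in substrate. The neighbour of midnight charged with 2.40 equiv of coupling partner has its clock scaled to 0.510, which gives 60.0% substrate. The first of the 3 rates falls in the same ratio, which puts the estimate for target at 0.557%. That flask gave 58.9% substrate and 0.612% target.

The data come from a simulation on assumed constants; the scatter is artificial.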